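**Retrosynthetic overview**
- Numbering: lactone O1, ring C2–C5, exocyclic C6, chain C7–C18, then the 3-furyl group. The palmitate is put on O4 last. The 2(5H)-furanone ring (O1, C2–C5) is the only ring built, closed late by Dieckmann C3–C4 bond formation in an enol propanoate.
- The (5E) C5=C6 alkene (O1 trans to C7) comes from a C5≡C6 ynoate by syn-hydrostannation, iodination and stereoretentive copper-mediated C5–O1 coupling. The ynoate comes from a terminal alkyne.
- Feature the plan rests on: the only stereocentre, C7, is a CH(CH3) between sp2 C6 and methylene C8. Both C7–C8 and C7–C6 are therefore made by stereospecific boron 1,2-shifts: lithiated ethyl carbamate plus the tail pinacol boronate, then lithiated vinyl carbamate, iodine and base to give the alkyne.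
- The tail boronate (C8–C18 and furan) comes from (2E,6E)-farnesyl acetate, with the terminal epoxide as a masked C8 aldehyde, and a 3-furylmethyl Grignard reagent. The furan ring is bought.

Key step: step 12

Assumption: the target is taken as encoded, (5E) at C5=C6 (O1 and C7 on opposite sides) and (S) at C7; commercial (+)-sparteine is the chiral diamine.

**Step 1**
Reactants: 1 (2E,6E)-farnesyl acetate
Product: 2 (2E,6E)-10-bromo-11-hydroxy-3,7,11-trimethyldodeca-2,6-dien-1-yl acetate (racemic at C10)
Conditions: NBS, THF/H2O, 0 °C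
Reagents that add atoms: N-bromosuccinimide (O=C1CCC(=O)N1Br); water (O)
Why: Bromohydrin formation (van Tamelen terminal functionalisation) should occur at the most electron-rich, least hindered terminal alkene, water opening the bromonium ion at the tertiary carbon; the racemic carbinol centre is lost in step 6.

**Step 2**
Reactants: 2 (2E,6E)-10-bromo-11-hydroxy-3,7,11-trimethyldodeca-2,6-dien-1-yl acetate
Product: 3 (2E,6E)-9-(3,3-dimethyloxiran-2-yl)-3,7-dimethylnona-2,6-dien-1-ol (racemic)
Conditions: K2CO3, MeOH, rt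
Reagents that add atoms: none
Why: Intramolecular Williamson closure of the alkoxide onto the C–Br carbon gives the epoxide, and the same medium transesterifies the allylic acetate to the free alcohol.

**Step 3**
Reactants: 3 (2E,6E)-9-(3,3-dimethyloxiran-2-yl)-3,7-dimethylnona-2,6-dien-1-ol
Product: 5 3-[(3E,7E)-9-chloro-3,7-dimethylnona-3,7-dien-1-yl]-2,2-dimethyloxirane, via allylic mesylate 4 (not isolated)
Conditions: MsCl, Et3N, CH2Cl2, −40 °C; then LiCl, DMF, 0 °C → rt
Reagents that add atoms: lithium chloride ([Li+].[Cl-])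
Why: SN2 displacement of the primary allylic mesylate by chloride under near-neutral conditions should keep the E alkene and leave the trisubstituted epoxide intact.

**Step 4**
Reactants: 6 furan-3-ylmethanol
Product: 7 3-(chloromethyl)furan
Conditions: SOCl2, pyridine, Et2O, 0 °C
Reagents that add atoms: thionyl chloride (ClS(Cl)=O)
Why: Chlorodehydroxylation through the chlorosulfite, with pyridine buffering the acid-sensitive furan; the volatile chloride is used at once.

**Step 5**
Reactants: 7 3-(chloromethyl)furan; 5 3-[(3E,7E)-9-chloro-3,7-dimethylnona-3,7-dien-1-yl]-2,2-dimethyloxirane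
Product: 9 3-[(3E,7E)-10-(3,3-dimethyloxiran-2-yl)-4,8-dimethyldeca-3,7-dien-1-yl]furan, via 3-furylmethylmagnesium chloride 8 (not isolated)
Conditions: 7, Mg, THF, rt; then 5, Li2CuCl4 (cat.), THF, 0 °C
Reagents that add atoms: none
Why: Copper-catalysed Grignard cross-coupling (Kochi–Tamura type) of the allylic chloride should take place at the primary carbon (SN2, not SN2') with retention of the E alkene and faster than opening of the hindered epoxide.

**Step 6**
Reactants: 9 3-[(3E,7E)-10-(3,3-dimethyloxiran-2-yl)-4,8-dimethyldeca-3,7-dien-1-yl]furan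
Product: 11 (4E,8E)-11-(furan-3-yl)-4,8-dimethylundeca-4,8-dienal, via vicinal diol 10 (not isolated)
Conditions: H5IO6, THF/H2O, 0 °C
Reagents that add atoms: none
Why: Acid-catalysed hydration of the epoxide followed by periodate glycol cleavage (Malaprade reaction) releases the C8 aldehyde; water enters at the tertiary carbon and leaves with the acetone, and the cold aqueous medium should outrun acid-triggered cyclisation onto the alkenes or the furan.

**Step 7**
Reactants: 11 (4E,8E)-11-(furan-3-yl)-4,8-dimethylundeca-4,8-dienal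
Product: 12 (4E,8E)-11-(furan-3-yl)-4,8-dimethylundeca-4,8-dien-1-ol
Conditions: NaBH4, MeOH, 0 °C
Reagents that add atoms: none
Why: Hydride reduction of the aldehyde; the alkenes and the furan are inert to borohydride.

**Step 8**
Reactants: 12 (4E,8E)-11-(furan-3-yl)-4,8-dimethylundeca-4,8-dien-1-ol
Product: 13 3-[(3E,7E)-11-iodo-4,8-dimethylundeca-3,7-dien-1-yl]furan
Conditions: I2, PPh3, imidazole, CH2Cl2, 0 °C
Reagents that add atoms: iodine (II)
Why: Appel-type iodination through the alkoxyphosphonium ion and SN2 attack by iodide, under neutral conditions that the furan and the trisubstituted alkenes tolerate.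

**Step 9**
Reactants: 13 3-[(3E,7E)-11-iodo-4,8-dimethylundeca-3,7-dien-1-yl]furan; 14 bis(pinacolato)diboron
Product: 15 2-[(4E,8E)-11-(furan-3-yl)-4,8-dimethylundeca-4,8-dien-1-yl]-4,4,5,5-tetramethyl-1,3,2-dioxaborolane
Conditions: CuI (cat.), PPh3, LiOMe, DMF, rt
Reagents that add atoms: none
Why: Copper-catalysed borylation of a primary alkyl iodide by a boryl–copper species formed from the diboron and LiOMe; the transient C8 radical has no favourable cyclisation onto the C11=C12 alkene.

**Step 10**
Reactants: 16 N,N-diisopropylcarbamoyl chloride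
Product: 17 ethyl N,N-diisopropylcarbamate
Conditions: EtOH, Et3N, CH2Cl2, reflux
Reagents that add atoms: ethanol (CCO)
Why: Acyl substitution at the carbamoyl chloride by ethanol with amine as acid scavenger.

**Step 11**
Reactants: 16 N,N-diisopropylcarbamoyl chloride
Product: 19 vinyl N,N-diisopropylcarbamate, via lithium ethenolate 18 (not isolated)
Conditions: n-BuLi, THF, 35 °C; then 16, DMPU, 0 °C → rt
Reagents that add atoms: tetrahydrofuran (C1CCOC1)
Why: α-Lithiation of THF and cycloreversion give ethene and lithium ethenolate, whose oxygen is acylated by the carbamoyl chloride in the presence of DMPU.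

**Step 12**
Reactants: 17 ethyl N,N-diisopropylcarbamate; 15 2-[(4E,8E)-11-(furan-3-yl)-4,8-dimethylundeca-4,8-dien-1-yl]-4,4,5,5-tetramethyl-1,3,2-dioxaborolane; 19 vinyl N,N-diisopropylcarbamate
Product: 28 3-[(3E,7E,12S)-4,8,12-trimethyltetradeca-3,7-dien-13-yn-1-yl]furan, via lithiated ethyl carbamate 20 (not isolated), via first boronate complex 21 (not isolated), via secondary boronate 22 (not isolated), via lithiated vinyl carbamate 23 (not isolated), via second boronate complex 24 (not isolated), via iodo boronate 25 (not isolated), via enol carbamate 26 (not isolated), via lithium acetylide 27 (not isolated)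
Conditions: 17, s-BuLi, (+)-sparteine, Et2O, −78 °C; 15, −78 → 35 °C; 23 (from 19, LiN(iPr)2, THF, −78 °C), −78 °C; I2, THF/MeOH, −78 °C; NaOMe, → 0 °C; solvent swap to THF; LiN(iPr)2, −78 °C → rt; aq. NH4Cl
Reagents that add atoms: none
Why: s-BuLi complexed by (+)-sparteine removes the pro-R α-proton of 17 to give configurationally stable (R)-20, which adds to the boron of 15 with retention to give 21, and on warming the tail alkyl group shifts from boron to carbon anti to the departing carbamate (inversion), forming C7–C8 and (S)-22. Lithiated vinyl carbamate 23 then adds to 22 to give 24, iodine activates the enol carbamate π-bond so that C7 shifts from boron to carbon with retention (forming C7–C6) to give 25, methoxide-induced anti elimination of boron and iodine gives 26, and LiN(iPr)2 removes a terminal vinylic proton and expels lithium carbamate to leave acetylide 27, which is protonated on work-up. The closest known reactions are the sparteine-mediated lithiation–borylation of primary alkyl carbamates and the Zweifel-type alkynylation of secondary pinacol boronates with α-lithiated vinyl carbamate, here run in sequence without isolating 22. No ring is closed. C7 is set by the reagent: (+)-sparteine fixes (R)-20, and the retention, inversion, retention sequence of the three stereospecific events converts this into (S) at C7 independently of the achiral tail. The furan and the two E alkenes must not meet s-BuLi, which is secured by adding 15 only after deprotonation is complete with 17 in slight excess over s-BuLi, and iodine must attack the boronate π-bond rather than the trisubstituted alkenes or the furan, which is secured by the much higher nucleophilicity of the anionic alkenyl boronate at −78 °C and by adding iodine only until its colour persists.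

**Step 13**
Reactants: 28 3-[(3E,7E,12S)-4,8,12-trimethyltetradeca-3,7-dien-13-yn-1-yl]furan
Product: 30 methyl (4S,8E,12E)-15-(furan-3-yl)-4,8,12-trimethylpentadeca-8,12-dien-2-ynoate, via alkynylmagnesium bromide 29 (not isolated)
Conditions: EtMgBr, THF, 0 → 40 °C; ClCO2Me, −20 °C → rt
Reagents that add atoms: methyl chloroformate (COC(Cl)=O)
Why: Ethylmagnesium bromide metalates only the terminal alkyne C–H (a Grignard reagent does not deprotonate the furan ring or the C7–H), and the alkynylmagnesium bromide is then acylated by the chloroformate (alkoxycarbonylation of an alkynyl Grignard reagent), which is far more electrophilic than the ynoate product.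

**Step 14**
Reactants: 30 methyl (4S,8E,12E)-15-(furan-3-yl)-4,8,12-trimethylpentadeca-8,12-dien-2-ynoate
Product: 31 methyl (2E,4S,8E,12E)-15-(furan-3-yl)-4,8,12-trimethyl-2-(tributylstannyl)pentadeca-2,8,12-trienoate
Conditions: Bu3SnH, Pd(PPh3)4 (cat.), THF, 0 °C → rt
Reagents that add atoms: tributyltin hydride (CCCC[SnH](CCCC)CCCC)
Why: Palladium-catalysed hydrostannation of an alkynoate adds H and Sn syn with tin on the ester-bearing carbon C5, away from branched C7, so C7 ends up cis to the ester carbon C4 and trans to tin.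

**Step 15**
Reactants: 31 methyl (2E,4S,8E,12E)-15-(furan-3-yl)-4,8,12-trimethyl-2-(tributylstannyl)pentadeca-2,8,12-trienoate
Product: 32 methyl (2E,4S,8E,12E)-15-(furan-3-yl)-2-iodo-4,8,12-trimethylpentadeca-2,8,12-trienoate
Conditions: I2 (1 equiv), CH2Cl2, 0 °C, dark
Reagents that add atoms: iodine (II)
Why: Iododestannylation is an ipso substitution with retention of alkene geometry, and the C–Sn bond should react with one equivalent of cold iodine well before the trisubstituted alkenes or the furan.

**Step 16**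
Reactants: 32 methyl (2E,4S,8E,12E)-15-(furan-3-yl)-2-iodo-4,8,12-trimethylpentadeca-2,8,12-trienoate
Product: 33 methyl (2E,4S,8E,12E)-15-(furan-3-yl)-4,8,12-trimethyl-2-(propanoyloxy)pentadeca-2,8,12-trienoate
Conditions: EtCO2Cs, CuI (cat.), 3,4,7,8-tetramethyl-1,10-phenanthroline, toluene, 70 °C, dark
Reagents that add atoms: cesium propanoate ([Cs+].CCC([O-])=O)
Why: Ullmann-type vinylic C–O coupling of an alkenyl iodide with a carboxylate (oxidative addition to a monovalent copper carboxylate, then C–O reductive elimination from trivalent copper) is stereoretentive, so O1 is installed trans to C7.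

**Step 17**
Reactants: 33 methyl (2E,4S,8E,12E)-15-(furan-3-yl)-4,8,12-trimethyl-2-(propanoyloxy)pentadeca-2,8,12-trienoate
Product: 35 (5E)-5-[(2S,6E,10E)-13-(furan-3-yl)-2,6,10-trimethyltrideca-6,10-dien-1-ylidene]-4-hydroxy-3-methylfuran-2(5H)-one, via lithium tetronate 34 (not isolated)
Conditions: LiN(SiMe3)2 (2.2 equiv), THF, −78 → 0 °C; cold 0.5 M HCl
Reagents that add atoms: none
Why: Dieckmann (Lacey–Dieckmann) condensation: the propanoate enolate attacks the neighbouring conjugated methyl ester in a 5-exo-trig acyl substitution that forms C3–C4, driven by deprotonation to the tetronate; no bond at C5=C6 or C7 is broken, so both stereo-elements should persist.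

**Step 18**
Reactants: 35 (5E)-5-[(2S,6E,10E)-13-(furan-3-yl)-2,6,10-trimethyltrideca-6,10-dien-1-ylidene]-4-hydroxy-3-methylfuran-2(5H)-one
Product: 36 (2E)-2-[(2S,6E,10E)-13-(furan-3-yl)-2,6,10-trimethyltrideca-6,10-dien-1-ylidene]-4-methyl-5-oxo-2,5-dihydrofuran-3-yl hexadecanoate
Conditions: palmitoyl chloride, Et3N, CH2Cl2, 0 °C
Reagents that add atoms: palmitoyl chloride (CCCCCCCCCCCCCCCC(Cl)=O)
Why: O-Acylation of the tetronic acid (a vinylogous carboxylic acid) at O4; C3 carries a methyl group, so no C-acylation product can form.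

**Compound list**
1 | (2E,6E)-farnesyl acetate | CC(C)=CCC/C(C)=C/CC/C(C)=C/COC(C)=O | starting material
2 | (2E,6E)-10-bromo-11-hydroxy-3,7,11-trimethyldodeca-2,6-dien-1-yl acetate (racemic) | CC(C)(O)C(Br)CC/C(C)=C/CC/C(C)=C/COC(C)=O | intermediate
3 | (2E,6E)-9-(3,3-dimethyloxiran-2-yl)-3,7-dimethylnona-2,6-dien-1-ol (racemic) | CC1(C)OC1CC/C(C)=C/CC/C(C)=C/CO | intermediate
4 | (2E,6E)-9-(3,3-dimethyloxiran-2-yl)-3,7-dimethylnona-2,6-dien-1-yl methanesulfonate | CC1(C)OC1CC/C(C)=C/CC/C(C)=C/COS(C)(=O)=O | intermediate (not isolated)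
5 | 3-[(3E,7E)-9-chloro-3,7-dimethylnona-3,7-dien-1-yl]-2,2-dimethyloxirane | CC1(C)OC1CC/C(C)=C/CC/C(C)=C/CCl | intermediate
6 | furan-3-ylmethanol | OCc1ccoc1 | starting material
7 | 3-(chloromethyl)furan | ClCc1ccoc1 | intermediate
8 | (furan-3-ylmethyl)magnesium chloride | Cl[Mg]Cc1ccoc1 | intermediate (not isolated)
9 | 3-[(3E,7E)-10-(3,3-dimethyloxiran-2-yl)-4,8-dimethyldeca-3,7-dien-1-yl]furan | CC1(C)OC1CC/C(C)=C/CC/C(C)=C/CCc1ccoc1 | intermediate
10 | (6E,10E)-13-(furan-3-yl)-2,6,10-trimethyltrideca-6,10-diene-2,3-diol | CC(C)(O)C(O)CC/C(C)=C/CC/C(C)=C/CCc1ccoc1 | intermediate (not isolated)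
11 | (4E,8E)-11-(furan-3-yl)-4,8-dimethylundeca-4,8-dienal | O=CCC/C(C)=C/CC/C(C)=C/CCc1ccoc1 | intermediate
12 | (4E,8E)-11-(furan-3-yl)-4,8-dimethylundeca-4,8-dien-1-ol | OCCC/C(C)=C/CC/C(C)=C/CCc1ccoc1 | intermediate
13 | 3-[(3E,7E)-11-iodo-4,8-dimethylundeca-3,7-dien-1-yl]furan | ICCC/C(C)=C/CC/C(C)=C/CCc1ccoc1 | intermediate
14 | bis(pinacolato)diboron | CC1(C)OB(OC1(C)C)B1OC(C)(C)C(C)(C)O1 | starting material
15 | 2-[(4E,8E)-11-(furan-3-yl)-4,8-dimethylundeca-4,8-dien-1-yl]-4,4,5,5-tetramethyl-1,3,2-dioxaborolane | CC1(C)OB(CCC/C(C)=C/CC/C(C)=C/CCc2ccoc2)OC1(C)C | intermediate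
16 | N,N-diisopropylcarbamoyl chloride | CC(C)N(C(C)C)C(Cl)=O | starting material
17 | ethyl N,N-diisopropylcarbamate | CCOC(=O)N(C(C)C)C(C)C | intermediate
18 | lithium ethenolate | [Li]OC=C | intermediate (not isolated)
19 | vinyl N,N-diisopropylcarbamate | C=COC(=O)N(C(C)C)C(C)C | intermediate
20 | (1R)-1-lithioethyl N,N-diisopropylcarbamate (as its (+)-sparteine complex) | [Li][C@H](C)OC(=O)N(C(C)C)C(C)C | intermediate (not isolated)
21 | lithium [(1R)-1-(N,N-diisopropylcarbamoyloxy)ethyl][(4E,8E)-11-(furan-3-yl)-4,8-dimethylundeca-4,8-dien-1-yl](pinacolato)borate | [Li+].CC1(C)O[B-](CCC/C(C)=C/CC/C(C)=C/CCc2ccoc2)([C@H](C)OC(=O)N(C(C)C)C(C)C)OC1(C)C | intermediate (not isolated)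
22 | 2-[(2S,6E,10E)-13-(furan-3-yl)-6,10-dimethyltrideca-6,10-dien-2-yl]-4,4,5,5-tetramethyl-1,3,2-dioxaborolane | CC1(C)OB([C@@H](C)CCC/C(C)=C/CC/C(C)=C/CCc2ccoc2)OC1(C)C | intermediate (not isolated)
23 | 1-lithioethenyl N,N-diisopropylcarbamate | [Li]C(=C)OC(=O)N(C(C)C)C(C)C | intermediate (not isolated)
24 | lithium [1-(N,N-diisopropylcarbamoyloxy)ethenyl][(2S,6E,10E)-13-(furan-3-yl)-6,10-dimethyltrideca-6,10-dien-2-yl](pinacolato)borate | [Li+].CC1(C)O[B-](C(=C)OC(=O)N(C(C)C)C(C)C)([C@@H](C)CCC/C(C)=C/CC/C(C)=C/CCc2ccoc2)OC1(C)C | intermediate (not isolated)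
25 | (3S,7E,11E)-14-(furan-3-yl)-1-iodo-3,7,11-trimethyl-2-(4,4,5,5-tetramethyl-1,3,2-dioxaborolan-2-yl)tetradeca-7,11-dien-2-yl N,N-diisopropylcarbamate (C2 epimers) | CC1(C)OB(C(CI)(OC(=O)N(C(C)C)C(C)C)[C@@H](C)CCC/C(C)=C/CC/C(C)=C/CCc2ccoc2)OC1(C)C | intermediate (not isolated)
26 | (3S,7E,11E)-14-(furan-3-yl)-3,7,11-trimethyltetradeca-1,7,11-trien-2-yl N,N-diisopropylcarbamate | C=C(OC(=O)N(C(C)C)C(C)C)[C@@H](C)CCC/C(C)=C/CC/C(C)=C/CCc1ccoc1 | intermediate (not isolated)
27 | lithium (3S,7E,11E)-14-(furan-3-yl)-3,7,11-trimethyltetradeca-7,11-dien-1-yn-1-ide | [Li]C#C[C@@H](C)CCC/C(C)=C/CC/C(C)=C/CCc1ccoc1 | intermediate (not isolated)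
28 | 3-[(3E,7E,12S)-4,8,12-trimethyltetradeca-3,7-dien-13-yn-1-yl]furan | C#C[C@@H](C)CCC/C(C)=C/CC/C(C)=C/CCc1ccoc1 | intermediate
29 | bromo[(3S,7E,11E)-14-(furan-3-yl)-3,7,11-trimethyltetradeca-7,11-dien-1-yn-1-yl]magnesium | Br[Mg]C#C[C@@H](C)CCC/C(C)=C/CC/C(C)=C/CCc1ccoc1 | intermediate (not isolated)
30 | methyl (4S,8E,12E)-15-(furan-3-yl)-4,8,12-trimethylpentadeca-8,12-dien-2-ynoate | COC(=O)C#C[C@@H](C)CCC/C(C)=C/CC/C(C)=C/CCc1ccoc1 | intermediate
31 | methyl (2E,4S,8E,12E)-15-(furan-3-yl)-4,8,12-trimethyl-2-(tributylstannyl)pentadeca-2,8,12-trienoate | COC(=O)/C(=C\[C@@H](C)CCC/C(C)=C/CC/C(C)=C/CCc1ccoc1)[Sn](CCCC)(CCCC)CCCC | intermediate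
32 | methyl (2E,4S,8E,12E)-15-(furan-3-yl)-2-iodo-4,8,12-trimethylpentadeca-2,8,12-trienoate | COC(=O)/C(I)=C\[C@@H](C)CCC/C(C)=C/CC/C(C)=C/CCc1ccoc1 | intermediate
33 | methyl (2E,4S,8E,12E)-15-(furan-3-yl)-4,8,12-trimethyl-2-(propanoyloxy)pentadeca-2,8,12-trienoate | CCC(=O)O/C(C(=O)OC)=C/[C@@H](C)CCC/C(C)=C/CC/C(C)=C/CCc1ccoc1 | intermediate
34 | lithium (2E)-2-[(2S,6E,10E)-13-(furan-3-yl)-2,6,10-trimethyltrideca-6,10-dien-1-ylidene]-4-methyl-5-oxo-2,5-dihydrofuran-3-olate | [Li+].[O-]C1=C(C)C(=O)O/C1=C/[C@@H](C)CCC/C(C)=C/CC/C(C)=C/CCc1ccoc1 | intermediate (not isolated)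
35 | (5E)-5-[(2S,6E,10E)-13-(furan-3-yl)-2,6,10-trimethyltrideca-6,10-dien-1-ylidene]-4-hydroxy-3-methylfuran-2(5H)-one | OC1=C(C)C(=O)O/C1=C/[C@@H](C)CCC/C(C)=C/CC/C(C)=C/CCc1ccoc1 | intermediate
36 | (2E)-2-[(2S,6E,10E)-13-(furan-3-yl)-2,6,10-trimethyltrideca-6,10-dien-1-ylidene]-4-methyl-5-oxo-2,5-dihydrofuran-3-yl hexadecanoate | CCCCCCCCCCCCCCCC(=O)OC1=C(C)C(=O)O/C1=C/[C@@H](C)CCC/C(C)=C/CC/C(C)=C/CCc1ccoc1 | target

**Step count**
Total: 18 steps. Longest linear sequence: 15 steps (1, 2, 3, 5, 6, 7, 8, 9, 12, 13, 14, 15, 16, 17, 18).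

**Steps most likely to fail**

Step 12. The one-flask sequence may stall at the second boronate-complex formation, because lithium carbamate and the diamine left from the first stage can compete for boron or bind iodine. Reversal of the first boronate complex before the 1,2-shift would also erode the enantiomeric purity at C7. The fallback sets out from secondary boronate 22, isolated after the first stage, and changes how C6 and C5 are brought in. Matteson homologation with chloromethyllithium (BrCH2Cl, n-BuLi, THF, −78 °C → rt) should insert C6 with retention to give 2-[(2R,6E,10E)-13-(furan-3-yl)-2,6,10-trimethyltrideca-6,10-dien-1-yl]-4,4,5,5-tetramethyl-1,3,2-dioxaborolane F1. Oxidation with NaOH/H2O2 should give (2S,6E,10E)-13-(furan-3-yl)-2,6,10-trimethyltrideca-6,10-dien-1-ol F2. Dess–Martin periodinane buffered with NaHCO3 should give (2S,6E,10E)-13-(furan-3-yl)-2,6,10-trimethyltrideca-6,10-dienal F3. Seyferth–Gilbert homologation with the Ohira–Bestmann reagent (K2CO3, MeOH, 0 °C) then adds C5 and comes back to the route at alkyne 28.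

Step 16. Carbon–oxygen reductive elimination at the hindered, ester-bearing alkenyl copper centre may be slow, so that protodeiodination competes. The alkene geometry may also be lost through reversible conjugate addition of carboxylate or iodide at C6. The fallback sets out from iodide 32 and reverses the polarity of the coupling. Miyaura borylation (bis(pinacolato)diboron, PdCl2(dppf), KOPh, toluene, 50 °C) should give, with retention, methyl (2Z,4S,8E,12E)-15-(furan-3-yl)-4,8,12-trimethyl-2-(4,4,5,5-tetramethyl-1,3,2-dioxaborolan-2-yl)pentadeca-2,8,12-trienoate F4. Chan–Lam-type oxidative coupling with propanoic acid (Cu(OAc)2, Et3N, 4 Å molecular sieves, air, CH2Cl2, rt), a known route from alkenyl boronates to enol esters, then comes back at enol propanoate 33.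

Step 17. The enolate of the enol ester may expel methylketene instead of cyclising, and the amide base may remove the γ-proton at C7 and scramble the stereocentre. The fallback sets out from iodide 32, bypasses 33, and closes the ring through O1–C5 instead of C3–C4. Reduction with iBu2AlH (CH2Cl2, −78 °C) should give (2E,4S,8E,12E)-15-(furan-3-yl)-2-iodo-4,8,12-trimethylpentadeca-2,8,12-trien-1-ol F5. Oxidation with MnO2 should give (2E,4S,8E,12E)-15-(furan-3-yl)-2-iodo-4,8,12-trimethylpentadeca-2,8,12-trienal F6. Aldol addition of the dilithium enediolate of propanoic acid (propanoic acid, 2 LiN(iPr)2, THF, −78 °C) should give (4E,6S,10E,14E)-17-(furan-3-yl)-3-hydroxy-4-iodo-2,6,10,14-tetramethylheptadeca-4,10,14-trienoic acid F7, as a diastereomer mixture at C2 and C3 that does not matter. Intramolecular copper-catalysed O-vinylation of the carboxylate (CuI, 1,10-phenanthroline, Cs2CO3, THF, 60 °C), a known closure of 4-halopent-4-enoic acids to enol lactones with retention, should give (5E)-5-[(2S,6E,10E)-13-(furan-3-yl)-2,6,10-trimethyltrideca-6,10-dien-1-ylidene]-4-hydroxy-3-methyloxolan-2-one F8. Dess–Martin oxidation of the C4 carbinol then gives the β-keto lactone, which is tetronic acid 35, where the route is rejoined.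

**Further compounds**
F1 | step 12 | 2-[(2R,6E,10E)-13-(furan-3-yl)-2,6,10-trimethyltrideca-6,10-dien-1-yl]-4,4,5,5-tetramethyl-1,3,2-dioxaborolane | CC1(C)OB(C[C@@H](C)CCC/C(C)=C/CC/C(C)=C/CCc2ccoc2)OC1(C)C
F2 | step 12 | (2S,6E,10E)-13-(furan-3-yl)-2,6,10-trimethyltrideca-6,10-dien-1-ol | OC[C@@H](C)CCC/C(C)=C/CC/C(C)=C/CCc1ccoc1
F3 | step 12 | (2S,6E,10E)-13-(furan-3-yl)-2,6,10-trimethyltrideca-6,10-dienal | O=C[C@@H](C)CCC/C(C)=C/CC/C(C)=C/CCc1ccoc1
F4 | step 16 | methyl (2Z,4S,8E,12E)-15-(furan-3-yl)-4,8,12-trimethyl-2-(4,4,5,5-tetramethyl-1,3,2-dioxaborolan-2-yl)pentadeca-2,8,12-trienoate | COC(=O)/C(B1OC(C)(C)C(C)(C)O1)=C\[C@@H](C)CCC/C(C)=C/CC/C(C)=C/CCc1ccoc1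
F5 | step 17 | (2E,4S,8E,12E)-15-(furan-3-yl)-2-iodo-4,8,12-trimethylpentadeca-2,8,12-trien-1-ol | OC/C(I)=C\[C@@H](C)CCC/C(C)=C/CC/C(C)=C/CCc1ccoc1
F6 | step 17 | (2E,4S,8E,12E)-15-(furan-3-yl)-2-iodo-4,8,12-trimethylpentadeca-2,8,12-trienal | O=C/C(I)=C\[C@@H](C)CCC/C(C)=C/CC/C(C)=C/CCc1ccoc1
F7 | step 17 | (4E,6S,10E,14E)-17-(furan-3-yl)-3-hydroxy-4-iodo-2,6,10,14-tetramethylheptadeca-4,10,14-trienoic acid | OC(=O)C(C)C(O)/C(I)=C\[C@@H](C)CCC/C(C)=C/CC/C(C)=C/CCc1ccoc1
F8 | step 17 | (5E)-5-[(2S,6E,10E)-13-(furan-3-yl)-2,6,10-trimethyltrideca-6,10-dien-1-ylidene]-4-hydroxy-3-methyloxolan-2-one | CC1C(O)/C(=C\[C@@H](C)CCC/C(C)=C/CC/C(C)=C/CCc2ccoc2)OC1=O
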